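Retrosynthesis: cut the stearate C–O bond and the O-methyl of a methyl tetronate; trace the exocyclic C5=C1' alkene back to a C5–C1' aldol bond between C5-lithiated 4-methoxy-3-methylfuran-2(5H)-one and an (S)-2-methyl aldehyde; open the furan into 4-phenyloxazole plus a terminal alkyne; cut the propargylic C–C bond to a farnesol-derived allylic bromide and 1-(trimethylsilyl)propyne.
Enabling feature: the furan has one carbon substituent at C3 and hydrogen at C2, C4 and C5, so C3–C4 is a masked terminal alkyne and C2–O1–C5 a masked C5–O1–C2 of an oxazole whose C4–N3 can leave as a nitrile.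
Forward: the farnesol chain is oxidised at its far end, reduced and converted into the 1,5-enyne; the furan ring is then made by oxazole cycloaddition and nitrile loss; the preformed butenolide ring is joined by aldol addition, the ylidene is made by elimination, and stearoylation comes last.
Stereochemistry: the single S centre comes from hydroxyl-directed Ru–BINAP hydrogenation; both chain alkenes are those of (2E,6E)-farnesol; the E ylidene comes from a stereospecific anti-elimination of the like-configured aldol.

Key step: step 9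

Assumption 1: Ru(OAc)2[(S)-BINAP] is taken to add H2 to the same face of the HOCH2–C=C unit as with geraniol, which here means 11S; if the sense proves opposite, the (R) ligand is used.
Assumption 2: compound 25 stands for the two like carbinols (5R,1'R,2'S drawn; 5S,1'S,2'S carried along), which share the C5/C1' relation and give the same alkene.

Step 1
Reactants: 1 (2E,6E)-farnesol
Product: 2 (2E,6E)-farnesyl acetate
Conditions: Ac2O, pyridine, DMAP (cat.), CH2Cl2, 0 °C → rt
Reagents that add atoms: acetic anhydride, CC(=O)OC(C)=O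
Why: DMAP-catalysed O-acetylation of the primary allylic alcohol, which masks C1 and makes the C2–C3 alkene the least reactive one toward SeO2 and toward hydroxyl-directed hydrogenation.

Step 2
Reactants: 2 (2E,6E)-farnesyl acetate
Product: 3 (2E,6E,10E)-12-hydroxy-3,7,11-trimethyldodeca-2,6,10-trien-1-yl acetate
Conditions: SeO2 (cat.), t-BuOOH, salicylic acid (cat.), CH2Cl2, 20 °C
Reagents that add atoms: tert-butyl hydroperoxide, CC(C)(C)OO (oxygen passed on through selenium dioxide, O=[Se]=O)
Why: Riley-type catalytic allylic oxidation (ene reaction, then [2,3]-sigmatropic shift) attacks the most electron-rich, acetate-remote terminal alkene at its E-methyl group, so the E-configured primary allylic alcohol should result.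

Step 3
Reactants: 3 (2E,6E,10E)-12-hydroxy-3,7,11-trimethyldodeca-2,6,10-trien-1-yl acetate
Product: 4 (2E,6E,11S)-12-hydroxy-3,7,11-trimethyldodeca-2,6-dien-1-yl acetate
Conditions: Ru(OAc)2[(S)-BINAP] (1 mol %), H2 (100 atm), MeOH, 20 °C
Reagents that add atoms: none
Why: Noyori hydroxyl-directed asymmetric hydrogenation reduces only the alkene that can chelate ruthenium through its free allylic hydroxyl, leaves the two other trisubstituted alkenes alone, and the chiral diphosphine selects the alkene face that gives the 11S centre.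

Step 4
Reactants: 4 (2E,6E,11S)-12-hydroxy-3,7,11-trimethyldodeca-2,6-dien-1-yl acetate
Product: 5 (2E,6E,11S)-12-[(tert-butyldimethylsilyl)oxy]-3,7,11-trimethyldodeca-2,6-dien-1-yl acetate
Conditions: TBSCl, imidazole, DMF, rt
Reagents that add atoms: tert-butyldimethylsilyl chloride, CC(C)(C)[Si](C)(C)Cl
Why: Imidazole-promoted silylation of the only free primary alcohol; the TBS ether is chosen because it survives carbonate methanolysis, organolithium alkylation and prolonged heating at 220 °C.

Step 5
Reactants: 5 (2E,6E,11S)-12-[(tert-butyldimethylsilyl)oxy]-3,7,11-trimethyldodeca-2,6-dien-1-yl acetate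
Product: 6 (2E,6E,11S)-12-[(tert-butyldimethylsilyl)oxy]-3,7,11-trimethyldodeca-2,6-dien-1-ol
Conditions: K2CO3 (cat.), MeOH, rt
Reagents that add atoms: none
Why: Base-catalysed transesterification (Zemplén-type methanolysis) removes the acetate while the silyl ether is inert.

Step 6
Reactants: 6 (2E,6E,11S)-12-[(tert-butyldimethylsilyl)oxy]-3,7,11-trimethyldodeca-2,6-dien-1-ol
Product: 8 {[(2S,6E,10E)-12-bromo-2,6,10-trimethyldodeca-6,10-dien-1-yl]oxy}(tert-butyl)dimethylsilane, via allylic methanesulfonate 7 (not isolated)
Conditions: MsCl, Et3N, THF, −45 °C; then LiBr, THF, −45 → 0 °C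
Reagents that add atoms: lithium bromide, [Li+].[Br-]
Why: Mesylation followed by SN2 displacement with bromide at low temperature converts the primary allylic alcohol into the bromide without allylic transposition or loss of E geometry; the bromide is used at once.

Step 7
Reactants: 8 {[(2S,6E,10E)-12-bromo-2,6,10-trimethyldodeca-6,10-dien-1-yl]oxy}(tert-butyl)dimethylsilane; 9 1-(trimethylsilyl)propyne
Product: 12 tert-butyldimethyl{[(2S,6E,10E)-2,6,10-trimethylpentadeca-6,10-dien-14-yn-1-yl]oxy}silane, via 3-lithio-1-(trimethylsilyl)propyne 10 (not isolated), via C-silylated enyne 11 (not isolated)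
Conditions: 9, n-BuLi, THF, −78 → −20 °C; 8, −78 → 0 °C; then MeOH, K2CO3, rt
Reagents that add atoms: none
Why: Propargylic lithiation and SN2 alkylation with the primary allylic bromide builds the 1,5-enyne (the silyl group steers attack to the propargylic terminus), and methoxide protodesilylation then frees the terminal alkyne while the O-silyl ether stays.

Step 8
Reactants: 13 2-bromoacetophenone
Product: 14 4-phenyloxazole
Conditions: HCONH2 (neat, excess), 130 °C
Reagents that add atoms: formamide, NC=O
Why: Bredereck oxazole synthesis: formamide is alkylated on oxygen by the α-bromo ketone and its nitrogen condenses with the carbonyl group, so phenyl ends up at C4 and C2 and C5 carry hydrogen.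

Step 9
Reactants: 12 tert-butyldimethyl{[(2S,6E,10E)-2,6,10-trimethylpentadeca-6,10-dien-14-yn-1-yl]oxy}silane; 14 4-phenyloxazole
Product: 16 tert-butyl{[(2S,6E,10E)-13-(furan-3-yl)-2,6,10-trimethyltrideca-6,10-dien-1-yl]oxy}dimethylsilane, via 3-phenyl-7-oxa-2-azabicyclo[2.2.1]hepta-2,5-diene adduct 15 (not isolated)
Conditions: 14 (3–5 equiv), hydroquinone (trace), neat, sealed tube, Ar, 220 °C
Reagents that add atoms: none
Why: The C5=C4–N3=C2 unit of the oxazole is the 4π partner and the terminal alkyne the 2π partner, so one concerted thermal [4+2] event joins the alkyne carbons to C2 and C5 and closes the six-membered ring of bicycle 15, after which a cycloreversion releases C4–N3 with its phenyl group as benzonitrile. The closest known reaction type is the oxazole–alkyne Diels–Alder/retro-Diels–Alder furan synthesis (Kondrat'eva-type cycloaddition with nitrile extrusion), which needs forcing heat for an unactivated alkyne. The furan ring therefore arises by cycloaddition and cycloreversion, not by cyclisation: the alkyne carbons become C3 and C4, and C5–O1–C2 of the oxazole becomes C2–O1–C5. No stereocentre is formed, and the existing S centre is a saturated carbon with no activating neighbour, so heat should leave it untouched. The step needs chemoselectivity for the alkyne over the two trisubstituted alkenes, which follows because alkene adducts cannot aromatise and revert whereas nitrile loss is irreversible; regiochemistry is immaterial because C2 and C5 of the oxazole both carry hydrogen and either orientation gives the same 3-substituted furan. Excess oxazole, exclusion of air and a radical inhibitor are meant to let the bimolecular addition outpace thermal reorganisation of the 1,5-enyne and 1,5-diene units, and the sensitive tetronate is attached only afterwards.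

Step 10
Reactants: 16 tert-butyl{[(2S,6E,10E)-13-(furan-3-yl)-2,6,10-trimethyltrideca-6,10-dien-1-yl]oxy}dimethylsilane
Product: 17 (2S,6E,10E)-13-(furan-3-yl)-2,6,10-trimethyltrideca-6,10-dien-1-ol
Conditions: Bu4NF, THF, 0 °C → rt
Reagents that add atoms: none
Why: Fluoride-induced cleavage of the silyl ether; furan, alkenes and the stereocentre are inert to it.

Step 11
Reactants: 17 (2S,6E,10E)-13-(furan-3-yl)-2,6,10-trimethyltrideca-6,10-dien-1-ol
Product: 18 (2S,6E,10E)-13-(furan-3-yl)-2,6,10-trimethyltrideca-6,10-dienal
Conditions: Dess–Martin periodinane, NaHCO3, CH2Cl2, 0 °C → rt; used at once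
Reagents that add atoms: none
Why: Buffered Dess–Martin oxidation stops at the aldehyde and is mild enough not to enolise the α-methyl stereocentre or harm the furan.

Step 12
Reactants: 19 ethyl 2-methyl-3-oxobutanoate
Product: 22 3-methyltetronic acid (4-hydroxy-3-methylfuran-2(5H)-one), via ethyl 2-bromo-2-methyl-3-oxobutanoate 20 (not isolated), via ethyl 4-bromo-2-methyl-3-oxobutanoate 21 (not isolated)
Conditions: Br2, CHCl3, 0 °C → rt; then neat, 110–130 °C
Reagents that add atoms: none
Why: Classical tetronic acid synthesis: bromination of the β-keto ester, HBr-mediated migration of bromine to the terminal methyl group, then thermal lactonisation in which the ester oxygen displaces bromide and the ethyl group is lost.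

Step 13
Reactants: 22 3-methyltetronic acid
Product: 23 4-methoxy-3-methylfuran-2(5H)-one
Conditions: Me2SO4, K2CO3, acetone, reflux
Reagents that add atoms: dimethyl sulfate, COS(=O)(=O)OC
Why: O-alkylation of the vinylogous acid gives the conjugated 4-methoxy butenolide (methyl tetronate), which protects the enol and allows deprotonation at C5.

Step 14
Reactants: 18 (2S,6E,10E)-13-(furan-3-yl)-2,6,10-trimethyltrideca-6,10-dienal; 23 4-methoxy-3-methylfuran-2(5H)-one
Product: 25 (5R)-5-[(1R,2S,6E,10E)-13-(furan-3-yl)-1-hydroxy-2,6,10-trimethyltrideca-6,10-dien-1-yl]-4-methoxy-3-methylfuran-2(5H)-one (like pair), via lithium 4-methoxy-3-methylfuran-2-olate 24 (not isolated)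
Conditions: 23, LiN(i-Pr)2, THF, −78 °C; 18, −78 °C; AcOH/THF quench; chromatography, like pair taken on
Reagents that add atoms: none
Why: Aldol addition of the C5-lithiated methyl tetronate (a 2-furanolate that can only react at C5) to the aldehyde at −78 °C should outrun enolisation of the α-branched aldehyde; the C5/C1' relation is not expected to be controlled, so the like pair is separated, its two members differing only in their relation to C2' and converging in step 15.

Step 15
Reactants: 25 like carbinol (5R,1'R,2'S and its 5S,1'S,2'S companion)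
Product: 27 (5E)-5-[(2S,6E,10E)-13-(furan-3-yl)-2,6,10-trimethyltrideca-6,10-dien-1-ylidene]-4-methoxy-3-methylfuran-2(5H)-one, via alkoxytriphenylphosphonium ion 26 (not isolated)
Conditions: PPh3, DIAD, THF, −20 °C → rt, dark
Reagents that add atoms: none
Why: Dehydration under Mitsunobu conditions is a stereospecific anti (E2) elimination of the alkoxyphosphonium ion, established for γ-(α-hydroxyalkyl)butenolides; with H-5 antiperiplanar to the leaving group the like carbinol places the chain cis to C4 and trans to O1, which is the E alkene, and the weakly basic medium avoids the E1cB path that would favour the Z isomer.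

Step 16
Reactants: 27 (5E)-5-[(2S,6E,10E)-13-(furan-3-yl)-2,6,10-trimethyltrideca-6,10-dien-1-ylidene]-4-methoxy-3-methylfuran-2(5H)-one
Product: 28 (5E)-5-[(2S,6E,10E)-13-(furan-3-yl)-2,6,10-trimethyltrideca-6,10-dien-1-ylidene]-4-hydroxy-3-methylfuran-2(5H)-one
Conditions: n-PrSLi (from n-PrSH, n-BuLi), HMPA, 20 °C; then 1 M HCl, 0 °C
Reagents that add atoms: none
Why: SN2 O-demethylation of the vinylogous methyl ester by the soft thiolate in a dipolar aprotic solvent; the tetronate anion that forms is no longer electrophilic, which should protect the E alkene from addition–elimination isomerisation.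

Step 17
Reactants: 28 (5E)-5-[(2S,6E,10E)-13-(furan-3-yl)-2,6,10-trimethyltrideca-6,10-dien-1-ylidene]-4-hydroxy-3-methylfuran-2(5H)-one
Product: 29 (2E)-2-[(2S,6E,10E)-13-(furan-3-yl)-2,6,10-trimethyltrideca-6,10-dien-1-ylidene]-4-methyl-5-oxo-2,5-dihydrofuran-3-yl octadecanoate (CNP0018186.1)
Conditions: n-C17H35COCl, Et3N, CH2Cl2, 0 °C; pH 7 work-up
Reagents that add atoms: stearoyl chloride, CCCCCCCCCCCCCCCCCC(=O)Cl
Why: O-acylation of the acidic tetronic acid hydroxyl with an acid chloride and a tertiary amine; C3 is blocked by methyl, so C-acylation cannot compete, and the mild base and neutral work-up spare the enol ester and the E alkene.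

Compound list
1 | (2E,6E)-farnesol | CC(C)=CCC/C(C)=C/CC/C(C)=C/CO | starting material
2 | (2E,6E)-farnesyl acetate | CC(C)=CCC/C(C)=C/CC/C(C)=C/COC(C)=O | intermediate
3 | (2E,6E,10E)-12-hydroxy-3,7,11-trimethyldodeca-2,6,10-trien-1-yl acetate | OC/C(C)=C/CC/C(C)=C/CC/C(C)=C/COC(C)=O | intermediate
4 | (2E,6E,11S)-12-hydroxy-3,7,11-trimethyldodeca-2,6-dien-1-yl acetate | OC[C@@H](C)CCC/C(C)=C/CC/C(C)=C/COC(C)=O | intermediate
5 | (2E,6E,11S)-12-[(tert-butyldimethylsilyl)oxy]-3,7,11-trimethyldodeca-2,6-dien-1-yl acetate | CC(C)(C)[Si](C)(C)OC[C@@H](C)CCC/C(C)=C/CC/C(C)=C/COC(C)=O | intermediate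
6 | (2E,6E,11S)-12-[(tert-butyldimethylsilyl)oxy]-3,7,11-trimethyldodeca-2,6-dien-1-ol | CC(C)(C)[Si](C)(C)OC[C@@H](C)CCC/C(C)=C/CC/C(C)=C/CO | intermediate
7 | (2E,6E,11S)-12-[(tert-butyldimethylsilyl)oxy]-3,7,11-trimethyldodeca-2,6-dien-1-yl methanesulfonate | CC(C)(C)[Si](C)(C)OC[C@@H](C)CCC/C(C)=C/CC/C(C)=C/COS(C)(=O)=O | intermediate (not isolated)
8 | {[(2S,6E,10E)-12-bromo-2,6,10-trimethyldodeca-6,10-dien-1-yl]oxy}(tert-butyl)dimethylsilane | CC(C)(C)[Si](C)(C)OC[C@@H](C)CCC/C(C)=C/CC/C(C)=C/CBr | intermediate
9 | 1-(trimethylsilyl)propyne | CC#C[Si](C)(C)C | starting material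
10 | 3-lithio-1-(trimethylsilyl)propyne | [Li]CC#C[Si](C)(C)C | intermediate (not isolated)
11 | tert-butyldimethyl{[(2S,6E,10E)-2,6,10-trimethyl-15-(trimethylsilyl)pentadeca-6,10-dien-14-yn-1-yl]oxy}silane | CC(C)(C)[Si](C)(C)OC[C@@H](C)CCC/C(C)=C/CC/C(C)=C/CCC#C[Si](C)(C)C | intermediate (not isolated)
12 | tert-butyldimethyl{[(2S,6E,10E)-2,6,10-trimethylpentadeca-6,10-dien-14-yn-1-yl]oxy}silane | CC(C)(C)[Si](C)(C)OC[C@@H](C)CCC/C(C)=C/CC/C(C)=C/CCC#C | intermediate
13 | 2-bromoacetophenone | O=C(CBr)c1ccccc1 | starting material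
14 | 4-phenyloxazole | c1ccc(cc1)-c1cocn1 | intermediate
15 | 3-phenyl-7-oxa-2-azabicyclo[2.2.1]hepta-2,5-diene carrying the chain at C5 (drawn; the C6 regioisomer gives the same furan; bridgehead configurations unspecified) | CC(C)(C)[Si](C)(C)OC[C@@H](C)CCC/C(C)=C/CC/C(C)=C/CCC1=CC2N=C(c3ccccc3)C1O2 | intermediate (not isolated)
16 | tert-butyl{[(2S,6E,10E)-13-(furan-3-yl)-2,6,10-trimethyltrideca-6,10-dien-1-yl]oxy}dimethylsilane | CC(C)(C)[Si](C)(C)OC[C@@H](C)CCC/C(C)=C/CC/C(C)=C/CCc1ccoc1 | intermediate
17 | (2S,6E,10E)-13-(furan-3-yl)-2,6,10-trimethyltrideca-6,10-dien-1-ol | OC[C@@H](C)CCC/C(C)=C/CC/C(C)=C/CCc1ccoc1 | intermediate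
18 | (2S,6E,10E)-13-(furan-3-yl)-2,6,10-trimethyltrideca-6,10-dienal | O=C[C@@H](C)CCC/C(C)=C/CC/C(C)=C/CCc1ccoc1 | intermediate
19 | ethyl 2-methyl-3-oxobutanoate | CCOC(=O)C(C)C(C)=O | starting material
20 | ethyl 2-bromo-2-methyl-3-oxobutanoate | CCOC(=O)C(C)(Br)C(C)=O | intermediate (not isolated)
21 | ethyl 4-bromo-2-methyl-3-oxobutanoate | CCOC(=O)C(C)C(=O)CBr | intermediate (not isolated)
22 | 3-methyltetronic acid (4-hydroxy-3-methylfuran-2(5H)-one) | CC1=C(O)COC1=O | intermediate
23 | 4-methoxy-3-methylfuran-2(5H)-one | COC1=C(C)C(=O)OC1 | intermediate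
24 | lithium 4-methoxy-3-methylfuran-2-olate | [Li+].[O-]c1occ(OC)c1C | intermediate (not isolated)
25 | (5R)-5-[(1R,2S,6E,10E)-13-(furan-3-yl)-1-hydroxy-2,6,10-trimethyltrideca-6,10-dien-1-yl]-4-methoxy-3-methylfuran-2(5H)-one (like carbinol; 5S,1'S,2'S companion carried along) | COC1=C(C)C(=O)O[C@@H]1[C@H](O)[C@@H](C)CCC/C(C)=C/CC/C(C)=C/CCc1ccoc1 | intermediate
26 | alkoxytriphenylphosphonium ion of 25 (Ph3P+–O on C1') | COC1=C(C)C(=O)O[C@@H]1[C@H](O[P+](c2ccccc2)(c2ccccc2)c2ccccc2)[C@@H](C)CCC/C(C)=C/CC/C(C)=C/CCc1ccoc1 | intermediate (not isolated)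
27 | (5E)-5-[(2S,6E,10E)-13-(furan-3-yl)-2,6,10-trimethyltrideca-6,10-dien-1-ylidene]-4-methoxy-3-methylfuran-2(5H)-one | COC1=C(C)C(=O)O/C1=C/[C@@H](C)CCC/C(C)=C/CC/C(C)=C/CCc1ccoc1 | intermediate
28 | (5E)-5-[(2S,6E,10E)-13-(furan-3-yl)-2,6,10-trimethyltrideca-6,10-dien-1-ylidene]-4-hydroxy-3-methylfuran-2(5H)-one | OC1=C(C)C(=O)O/C1=C/[C@@H](C)CCC/C(C)=C/CC/C(C)=C/CCc1ccoc1 | intermediate
29 | (2E)-2-[(2S,6E,10E)-13-(furan-3-yl)-2,6,10-trimethyltrideca-6,10-dien-1-ylidene]-4-methyl-5-oxo-2,5-dihydrofuran-3-yl octadecanoate | CCCCCCCCCCCCCCCCCC(=O)OC1=C(C)C(=O)O/C1=C/[C@@H](C)CCC/C(C)=C/CC/C(C)=C/CCc1ccoc1 | target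

Total step count: 17.
Longest linear sequence: 14 steps (steps 1–7, 9–11, 14–17); step 8 and steps 12–13 are side branches.

Steps most likely to fail

Step 9. At 220 °C the bimolecular cycloaddition may be outrun by thermal reorganisation of the substrate (Cope-type shift of the 1,5-enyne to an allene, slow E/Z drift of the 1,5-diene units, oligomerisation), or conversion may stall as the oxazole degrades. The fallback sets out from bromide 8. Displacement with PhSO2Na (DMF, 20 °C) should give the allylic phenyl sulfone F1. Its α-lithio derivative (n-BuLi, THF, −78 °C) is alkylated with commercial 3-(bromomethyl)furan to the branched sulfone F2. Reductive desulfonylation with LiBHEt3 and catalytic PdCl2(dppp) (THF, 0 °C), which keeps position and E geometry of the allylic alkene, comes back to the route at furan 16. In this case the furan ring is bought instead of built.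

Step 14. The addition is not expected to control the relative configuration at C5/C1', so a large share of the material may end up as the unlike carbinols, which the anti-elimination of step 15 would turn into the Z alkene. The fallback sets out from aldehyde 18 through the same addition to 23 and uses the separated unlike carbinol pair F3. Treatment with methyl N-(triethylammoniosulfonyl)carbamate (Burgess reagent; THF, 50 °C) dehydrates through a cyclic syn-elimination of the sulfamate ester. For the unlike relation this places the chain cis to C4, so it comes back to the route at the E ylidene 27 and both diastereomer pairs converge.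

Step 3. Enantioface discrimination may be insufficient, because a 2-methyl allylic alcohol is a less proven substrate for the hydroxyl-directed hydrogenation than 3-substituted ones. The fallback sets out from allylic alcohol 3 and uses a carboxylate as the directing group instead. MnO2 (CH2Cl2) should give the enal F4, and Pinnick oxidation (NaClO2, NaH2PO4, 2-methyl-2-butene, t-BuOH/H2O) the 2-methyl-2-enoic acid F5. Hydrogenation with Ru(OAc)2[(S)-H8-BINAP] (H2, MeOH), well established for tiglic-acid-type substrates, should give the 2S acid F6 (the ligand antipode is chosen by that analogy). Activation as the mixed carbonic anhydride F7 (i-BuOCOCl, N-methylmorpholine, THF, −15 °C) and reduction with NaBH4 (THF/H2O, 0 °C), which spares the acetate, comes back to the route at alcohol 4.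

Further compounds
F1 | step 9 | tert-butyldimethyl{[(2S,6E,10E)-2,6,10-trimethyl-12-(phenylsulfonyl)dodeca-6,10-dien-1-yl]oxy}silane | CC(C)(C)[Si](C)(C)OC[C@@H](C)CCC/C(C)=C/CC/C(C)=C/CS(=O)(=O)c1ccccc1
F2 | step 9 | tert-butyl{[(2S,6E,10E)-13-(furan-3-yl)-2,6,10-trimethyl-12-(phenylsulfonyl)trideca-6,10-dien-1-yl]oxy}dimethylsilane (both C12 epimers) | CC(C)(C)[Si](C)(C)OC[C@@H](C)CCC/C(C)=C/CC/C(C)=C/C(Cc1ccoc1)S(=O)(=O)c1ccccc1
F3 | step 14 | (5S)-5-[(1R,2S,6E,10E)-13-(furan-3-yl)-1-hydroxy-2,6,10-trimethyltrideca-6,10-dien-1-yl]-4-methoxy-3-methylfuran-2(5H)-one (unlike carbinol; 5R,1'S,2'S companion included) | COC1=C(C)C(=O)O[C@H]1[C@H](O)[C@@H](C)CCC/C(C)=C/CC/C(C)=C/CCc1ccoc1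
F4 | step 3 | (2E,6E,10E)-3,7,11-trimethyl-12-oxododeca-2,6,10-trien-1-yl acetate | O=C/C(C)=C/CC/C(C)=C/CC/C(C)=C/COC(C)=O
F5 | step 3 | (2E,6E,10E)-12-acetoxy-2,6,10-trimethyldodeca-2,6,10-trienoic acid | OC(=O)/C(C)=C/CC/C(C)=C/CC/C(C)=C/COC(C)=O
F6 | step 3 | (2S,6E,10E)-12-acetoxy-2,6,10-trimethyldodeca-6,10-dienoic acid | OC(=O)[C@@H](C)CCC/C(C)=C/CC/C(C)=C/COC(C)=O
F7 | step 3 | (2S,6E,10E)-12-acetoxy-2,6,10-trimethyldodeca-6,10-dienoic isobutyl carbonic anhydride | CC(C)COC(=O)OC(=O)[C@@H](C)CCC/C(C)=C/CC/C(C)=C/COC(C)=O
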